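## Retrosynthetic overview

1. The target comes from its bis-silyl ether by one global desilylation.
2. Key disconnection: the C3–C1′ bond between the lactone α-carbon and the ketone-bearing dienyl chain. The lactone enters as its α-bromide (α-carbon as the electrophile) and the chain as a dienylzinc, joined under nickel catalysis. The methyl ketone is carried through that flask as a masked Weinreb adduct.
3. The only ring, the γ-lactone, is closed before the union: anti-crotylboration of an α-methyl dienal (sets C4 and C5), hydroboration, oxidative lactonisation, α-bromination.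
4. The dienal comes from hexanal and formaldehyde (organocatalytic α-hydroxymethylation sets the side-chain centre) and two Wittig homologations.
5. The dienyl partner comes from (E)-pent-2-en-4-yn-1-ol: methylalumination/iodination, oxidation, Evans syn-aldol (sets the hydroxy/methyl pair), Weinreb amide, silylation.

Assumption: the stereochemistry is taken exactly as written in the SMILES, i.e. lactone 3S,4S,5S (all-trans), 6R in the C5 side chain, 5S,6R in the C3 side chain, all four C=C bonds E.

## Route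

Step 1
Reactants: 1 hexanal; 2 formaldehyde (37% aqueous); 3 (triphenylphosphoranylidene)acetaldehyde
Product: 5 (R,E)-4-(hydroxymethyl)oct-2-enal, via (S)-2-(hydroxymethyl)hexanal 4 (not isolated)
Conditions: (R)-2-[diphenyl(trimethylsilyloxy)methyl]pyrrolidine (10 mol %), pH 7 phosphate buffer, toluene, rt; toluene layer separated, then 3, rt → 40 °C
Reagents that add atoms: none
Why: Enamine-catalysed α-hydroxymethylation followed by Wittig olefination: the diarylprolinol silyl ether shields one face of the E-enamine so that formaldehyde adds to give the 2S aldehyde (the R catalyst is chosen by the usual steric-shielding model), and the stabilised ylide traps the labile β-hydroxy aldehyde as the E-enal without touching the new centre.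

Step 2
Reactants: 5 hydroxy enal
Product: 6 (R,E)-4-{[(tert-butyldimethylsilyl)oxy]methyl}oct-2-enal
Conditions: TBSCl, imidazole, CH2Cl2, 0 °C → rt
Reagents that add atoms: tert-butyldimethylsilyl chloride, CC(C)(C)[Si](C)(C)Cl
Why: Imidazole-mediated silylation of a primary alcohol, which leaves the enal and the stereocentre untouched.

Step 3
Reactants: 6 silyl ether enal; 7 2-(triphenylphosphoranylidene)propanal
Product: 8 (2E,4E,6R)-6-{[(tert-butyldimethylsilyl)oxy]methyl}-2-methyldeca-2,4-dienal
Conditions: toluene, 90 °C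
Reagents that add atoms: none
Why: Wittig olefination with a stabilised α-methyl ylide gives the E-trisubstituted enal under neutral conditions that do not epimerise the γ-stereocentre.

Step 4
Reactants: 8 dienal; 9 trans-2-butene
Product: 12 (3S,4S,5E,7E,9R)-9-{[(tert-butyldimethylsilyl)oxy]methyl}-3,5-dimethyltrideca-1,5,7-trien-4-ol, via (E)-crotyldiisopinocampheylborane 10 (not isolated), via diisopinocampheylborinate of the adduct 11 (not isolated)
Conditions: KOt-Bu, n-BuLi, THF, −78 → −45 °C; (−)-Ipc2BOMe [from (+)-α-pinene], −78 °C; BF3·OEt2; then 8, −78 °C; NaOH, H2O2, 0 °C → rt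
Reagents that add atoms: none
Why: Brown crotylboration: the E-crotylborane reacts through a chair Zimmerman–Traxler transition state to give the anti adduct, and the isopinocampheyl groups derived from (+)-α-pinene direct attack to the Si face of the aldehyde, setting 3S,4S (the later C4 and C5 of the lactone).

Step 5
Reactants: 12 homoallylic alcohol
Product: 14 (3S,4S,5E,7E,9R)-9-{[(tert-butyldimethylsilyl)oxy]methyl}-3,5-dimethyltrideca-5,7-diene-1,4-diol, via bis(9-BBN) adduct 13 (not isolated)
Conditions: 9-BBN (2.5 equiv), THF, 0 °C → rt; then NaOH, H2O2, 0 °C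
Reagents that add atoms: hydrogen peroxide, OO
Why: Hydroboration–oxidation: bulky 9-BBN adds anti-Markovnikov to the monosubstituted terminal alkene much faster than to the hindered conjugated diene, and C–B oxidation with retention gives the primary alcohol without affecting the stereocentres.

Step 6
Reactants: 14 1,4-diol
Product: 15 (4S,5S)-5-[(2E,4E,6R)-6-{[(tert-butyldimethylsilyl)oxy]methyl}deca-2,4-dien-2-yl]-4-methyloxolan-2-one
Conditions: TEMPO (20 mol %), PhI(OAc)2 (2.5 equiv), CH2Cl2, rt
Reagents that add atoms: none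
Why: TEMPO/PhI(OAc)2 oxidative lactonisation of a 1,4-diol: the oxoammonium salt oxidises the unhindered primary alcohol in preference to the secondary allylic one and the oxidation runs on through the cyclic hemiacetal stage to the γ-lactone, closing the ring with both stereocentres intact.

Step 7
Reactants: 15 lactone
Product: 17 (3S,4R,5S)-3-bromo-5-[(2E,4E,6R)-6-{[(tert-butyldimethylsilyl)oxy]methyl}deca-2,4-dien-2-yl]-4-methyloxolan-2-one (major 3,4-trans epimer; the 3R epimer is carried along), via trimethylsilyl ketene acetal 16 (not isolated)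
Conditions: LiN(SiMe3)2, Me3SiCl, THF, −78 °C; then NBS, −78 °C
Reagents that add atoms: N-bromosuccinimide, O=C1CCC(=O)N1Br
Why: Electrophilic α-bromination of a silyl ketene acetal: NBS attacks the electron-rich ketene acetal far faster than the diene and mainly anti to the C4 methyl group, and the C3 configuration does not matter because the next bond formation is stereoconvergent.

Step 8
Reactants: 18 (E)-pent-2-en-4-yn-1-ol
Product: 20 (2E,4E)-5-iodo-4-methylpenta-2,4-dien-1-ol, via dimethylalkenylalane 19 (not isolated)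
Conditions: Me3Al (3 equiv), Cp2ZrCl2 (25 mol %), ClCH2CH2Cl, 0 °C → rt; then I2, THF, −30 → 0 °C
Reagents that add atoms: trimethylaluminium, C[Al](C)C; iodine, II
Why: Negishi zirconium-catalysed methylalumination and iodinolysis: syn addition of Me–Al across the terminal alkyne puts aluminium at the terminus cis to the new methyl group, and iodine replaces aluminium with retention to give the E-trisubstituted vinyl iodide.

Step 9
Reactants: 20 iododienol
Product: 21 (2E,4E)-5-iodo-4-methylpenta-2,4-dienal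
Conditions: MnO2 (15 equiv), CH2Cl2, rt
Reagents that add atoms: none
Why: MnO2 oxidation is selective for the allylic alcohol and gives the dienal without alkene isomerisation.

Step 10
Reactants: 21 iododienal; 22 (R)-4-benzyl-3-propionyloxazolidin-2-one
Product: 25 (R)-4-benzyl-3-[(2R,3S,4E,6E)-3-hydroxy-7-iodo-2,6-dimethylhepta-4,6-dienoyl]oxazolidin-2-one, via dibutylboron Z-enolate 23 (not isolated), via dibutylboron aldolate 24 (not isolated)
Conditions: 22, Bu2BOTf, Et3N, CH2Cl2, −78 → 0 °C; then 21, −78 → 0 °C; pH 7 buffer, MeOH, H2O2, 0 °C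
Reagents that add atoms: none
Why: Evans syn-aldol reaction: the Z-boron enolate adds through a chair Zimmerman–Traxler transition state on the enolate face opposite the benzyl group, which with the R auxiliary gives the 2R,3S syn adduct.

Step 11
Reactants: 25 aldol adduct
Product: 26 (2R,3S,4E,6E)-3-hydroxy-7-iodo-N-methoxy-N,2,6-trimethylhepta-4,6-dienamide
Conditions: MeNHOMe·HCl, Me3Al, CH2Cl2, −20 → 0 °C
Reagents that add atoms: N,O-dimethylhydroxylamine hydrochloride, CNOC.Cl
Why: Weinreb transamidation: the aluminium amide, assisted by the free β-hydroxyl, cleaves the exocyclic imide carbonyl without epimerisation and releases the auxiliary.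

Step 12
Reactants: 26 hydroxy Weinreb amide
Product: 27 (2R,3S,4E,6E)-7-iodo-N-methoxy-N,2,6-trimethyl-3-[(triethylsilyl)oxy]hepta-4,6-dienamide
Conditions: Et3SiCl, imidazole, DMF, 0 °C
Reagents that add atoms: chlorotriethylsilane, CC[Si](Cl)(CC)CC
Why: Imidazole-mediated silylation protects the secondary alcohol for the organolithium chemistry of the next step.

Step 13
Reactants: 27 silylated iodo Weinreb amide (1.5 equiv); 17 α-bromo lactone
Product: 32 (3S,4S,5S)-5-[(2E,4E,6R)-6-{[(tert-butyldimethylsilyl)oxy]methyl}deca-2,4-dien-2-yl]-3-[(1E,3E,5S,6R)-2,6-dimethyl-7-oxo-5-[(triethylsilyl)oxy]octa-1,3-dien-1-yl]-4-methyloxolan-2-one, via lithium hemiaminal 28 (not isolated), via dienyllithium 29 (not isolated), via dienylzinc bromide 30 (not isolated), via coupled lithium hemiaminal 31 (not isolated)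
Conditions: 27, MeLi, Et2O, −78 °C; t-BuLi (2 equiv), −78 °C; ZnBr2, THF, −78 → −20 °C; then 17, NiCl2·glyme (10 mol %), 4,4′-di-tert-butyl-2,2′-bipyridine (12 mol %), THF/DMA, −20 → 0 °C; aq. NH4Cl
Reagents that add atoms: methyllithium, C[Li]
Why: Proposed new method: MeLi adds to the Weinreb amide to give a stable chelated tetrahedral adduct that masks the future ketone while t-BuLi exchanges the iodide with retention and ZnBr2 gives the dienylzinc; after transmetallation the monovalent alkenylnickel abstracts bromine from 17 to give a planar α-lactonyl radical (so both C3 epimers converge), which recombines with alkenylnickel and is reductively eliminated from trivalent nickel on the face anti to the C4 methyl group to set 3S, with the lactone α-carbon acting as the electrophile, and aqueous work-up releases the methyl ketone; the closest known reaction type is the stereoconvergent nickel-catalysed Negishi alkenylation and arylation of secondary α-halo carbonyl compounds.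

Step 14
Reactants: 32 bis-silyl ether
Product: 33 (3S,4S,5S)-3-[(1E,3E,5S,6R)-5-hydroxy-2,6-dimethyl-7-oxoocta-1,3-dien-1-yl]-5-[(2E,4E,6R)-6-(hydroxymethyl)deca-2,4-dien-2-yl]-4-methyloxolan-2-one (CNP0187795.2)
Conditions: HF·pyridine, pyridine, THF, 0 °C → rt
Reagents that add atoms: none
Why: Buffered fluoride desilylation removes the primary TBS and secondary TES ethers without epimerising C3 or the ketone α-carbon and without dehydrating the β-hydroxy ketone.

## Compound list

1 | hexanal | CCCCCC=O | starting material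
2 | formaldehyde | C=O | starting material
3 | (triphenylphosphoranylidene)acetaldehyde | O=CC=P(c1ccccc1)(c1ccccc1)c1ccccc1 | starting material
4 | (S)-2-(hydroxymethyl)hexanal | CCCC[C@@H](CO)C=O | intermediate (not isolated)
5 | (R,E)-4-(hydroxymethyl)oct-2-enal | CCCC[C@H](/C=C/C=O)CO | intermediate
6 | (R,E)-4-{[(tert-butyldimethylsilyl)oxy]methyl}oct-2-enal | CCCC[C@H](/C=C/C=O)CO[Si](C)(C)C(C)(C)C | intermediate
7 | 2-(triphenylphosphoranylidene)propanal | CC(C=O)=P(c1ccccc1)(c1ccccc1)c1ccccc1 | starting material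
8 | (2E,4E,6R)-6-{[(tert-butyldimethylsilyl)oxy]methyl}-2-methyldeca-2,4-dienal | CCCC[C@H](/C=C/C=C(\C)C=O)CO[Si](C)(C)C(C)(C)C | intermediate
9 | trans-2-butene | C/C=C/C | starting material
10 | (E)-crotyldiisopinocampheylborane, Ipc groups from (+)-α-pinene | C/C=C/CB([C@@H]1C[C@@H]2C[C@H]([C@H]1C)C2(C)C)[C@@H]1C[C@@H]2C[C@H]([C@H]1C)C2(C)C | intermediate (not isolated)
11 | O-diisopinocampheylboryl derivative (borinate) of alcohol 12 | CCCC[C@H](/C=C/C=C(\C)[C@@H](OB([C@@H]1C[C@@H]2C[C@H]([C@H]1C)C2(C)C)[C@@H]1C[C@@H]2C[C@H]([C@H]1C)C2(C)C)[C@@H](C)C=C)CO[Si](C)(C)C(C)(C)C | intermediate (not isolated)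
12 | (3S,4S,5E,7E,9R)-9-{[(tert-butyldimethylsilyl)oxy]methyl}-3,5-dimethyltrideca-1,5,7-trien-4-ol | CCCC[C@H](/C=C/C=C(\C)[C@@H](O)[C@@H](C)C=C)CO[Si](C)(C)C(C)(C)C | intermediate
13 | bis(9-BBN) adduct of 12: C1 bonded to boron, C4 oxygen bonded to boron | CCCC[C@H](/C=C/C=C(\C)[C@@H](OB1C2CCCC1CCC2)[C@@H](C)CCB1C2CCCC1CCC2)CO[Si](C)(C)C(C)(C)C | intermediate (not isolated)
14 | (3S,4S,5E,7E,9R)-9-{[(tert-butyldimethylsilyl)oxy]methyl}-3,5-dimethyltrideca-5,7-diene-1,4-diol | CCCC[C@H](/C=C/C=C(\C)[C@@H](O)[C@@H](C)CCO)CO[Si](C)(C)C(C)(C)C | intermediate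
15 | (4S,5S)-5-[(2E,4E,6R)-6-{[(tert-butyldimethylsilyl)oxy]methyl}deca-2,4-dien-2-yl]-4-methyloxolan-2-one | CCCC[C@H](/C=C/C=C(\C)[C@H]1OC(=O)C[C@@H]1C)CO[Si](C)(C)C(C)(C)C | intermediate
16 | trimethylsilyl ketene acetal of 15 (2-trimethylsilyloxy-4,5-dihydrofuran) | CCCC[C@H](/C=C/C=C(\C)[C@H]1OC(O[Si](C)(C)C)=C[C@@H]1C)CO[Si](C)(C)C(C)(C)C | intermediate (not isolated)
17 | (3S,4R,5S)-3-bromo-5-[(2E,4E,6R)-6-{[(tert-butyldimethylsilyl)oxy]methyl}deca-2,4-dien-2-yl]-4-methyloxolan-2-one (major epimer shown; used together with its 3R epimer) | CCCC[C@H](/C=C/C=C(\C)[C@H]1OC(=O)[C@@H](Br)[C@@H]1C)CO[Si](C)(C)C(C)(C)C | intermediate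
18 | (E)-pent-2-en-4-yn-1-ol | C#C/C=C/CO | starting material
19 | (2E,4E)-5-(dimethylalumanyl)-4-methylpenta-2,4-dien-1-ol, O-dimethylaluminium alkoxide | C[Al](C)/C=C(\C)/C=C/CO[Al](C)C | intermediate (not isolated)
20 | (2E,4E)-5-iodo-4-methylpenta-2,4-dien-1-ol | I/C=C(\C)/C=C/CO | intermediate
21 | (2E,4E)-5-iodo-4-methylpenta-2,4-dienal | I/C=C(\C)/C=C/C=O | intermediate
22 | (R)-4-benzyl-3-propionyloxazolidin-2-one | CCC(=O)N1[C@H](Cc2ccccc2)COC1=O | starting material
23 | dibutylboron Z-enolate of 22 | C/C=C(\OB(CCCC)CCCC)N1[C@H](Cc2ccccc2)COC1=O | intermediate (not isolated)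
24 | O-dibutylboryl aldolate of 25 | I/C=C(\C)/C=C/[C@H](OB(CCCC)CCCC)[C@@H](C)C(=O)N1[C@H](Cc2ccccc2)COC1=O | intermediate (not isolated)
25 | (R)-4-benzyl-3-[(2R,3S,4E,6E)-3-hydroxy-7-iodo-2,6-dimethylhepta-4,6-dienoyl]oxazolidin-2-one | I/C=C(\C)/C=C/[C@H](O)[C@@H](C)C(=O)N1[C@H](Cc2ccccc2)COC1=O | intermediate
26 | (2R,3S,4E,6E)-3-hydroxy-7-iodo-N-methoxy-N,2,6-trimethylhepta-4,6-dienamide | I/C=C(\C)/C=C/[C@H](O)[C@@H](C)C(=O)N(C)OC | intermediate
27 | (2R,3S,4E,6E)-7-iodo-N-methoxy-N,2,6-trimethyl-3-[(triethylsilyl)oxy]hepta-4,6-dienamide | I/C=C(\C)/C=C/[C@H](O[Si](CC)(CC)CC)[C@@H](C)C(=O)N(C)OC | intermediate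
28 | lithium hemiaminal from MeLi addition to 27 (hemiaminal carbon unassigned) | I/C=C(\C)/C=C/[C@H](O[Si](CC)(CC)CC)[C@@H](C)C(C)(O[Li])N(C)OC | intermediate (not isolated)
29 | dienyllithium from iodine–lithium exchange of 28 | [Li]/C=C(\C)/C=C/[C@H](O[Si](CC)(CC)CC)[C@@H](C)C(C)(O[Li])N(C)OC | intermediate (not isolated)
30 | dienylzinc bromide from 29 and ZnBr2 | Br[Zn]/C=C(\C)/C=C/[C@H](O[Si](CC)(CC)CC)[C@@H](C)C(C)(O[Li])N(C)OC | intermediate (not isolated)
31 | coupled product still carrying the lithium hemiaminal | CCCC[C@H](/C=C/C=C(\C)[C@H]1OC(=O)[C@@H](/C=C(C)/C=C/[C@H](O[Si](CC)(CC)CC)[C@@H](C)C(C)(O[Li])N(C)OC)[C@@H]1C)CO[Si](C)(C)C(C)(C)C | intermediate (not isolated)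
32 | (3S,4S,5S)-5-[(2E,4E,6R)-6-{[(tert-butyldimethylsilyl)oxy]methyl}deca-2,4-dien-2-yl]-3-[(1E,3E,5S,6R)-2,6-dimethyl-7-oxo-5-[(triethylsilyl)oxy]octa-1,3-dien-1-yl]-4-methyloxolan-2-one | CCCC[C@H](/C=C/C=C(\C)[C@H]1OC(=O)[C@@H](/C=C(C)/C=C/[C@H](O[Si](CC)(CC)CC)[C@@H](C)C(C)=O)[C@@H]1C)CO[Si](C)(C)C(C)(C)C | intermediate
33 | (3S,4S,5S)-3-[(1E,3E,5S,6R)-5-hydroxy-2,6-dimethyl-7-oxoocta-1,3-dien-1-yl]-5-[(2E,4E,6R)-6-(hydroxymethyl)deca-2,4-dien-2-yl]-4-methyloxolan-2-one | CCCC[C@H](/C=C/C=C(\C)[C@H]1OC(=O)[C@@H](/C=C(C)/C=C/[C@H](O)[C@@H](C)C(C)=O)[C@@H]1C)CO | target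

## Step count and risks

Total: 14 steps. Longest linear sequence: 9 steps (1–7, 13, 14); the dienyl partner takes 5 steps (8–12).

The three steps most likely to fail, each with one fallback:

First, the nickel-catalysed union (step 13). The one-flask masking and metalation of 27 may not stay clean, low-valent nickel may ionise the allylic C5–O bond of the lactone, and the coupling itself has no direct precedent on an α-bromo lactone with a functionalised dienylzinc. The fallback sets out from 27 (17 is used unchanged) and comes back at 32. 27 is treated with MeMgBr (THF, 0 °C) and isolated as the methyl ketone (3R,4S,5E,7E)-8-iodo-3,7-dimethyl-4-[(triethylsilyl)oxy]octa-5,7-dien-2-one F1. F1 and 17 are then joined as two halides, with no preformed organometallic, by a nickel-catalysed reductive cross-electrophile coupling (NiBr2·glyme 10 mol %, 4,4′-di-tert-butyl-2,2′-bipyridine, Mn powder, NaI, DMA, rt). The alkenylnickel formed by oxidative addition of F1 captures the same α-lactonyl radical anti to the C4 methyl group and gives 32 directly.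

Second, the organocatalytic hydroxymethylation with in-flask Wittig trapping (step 1). The β-hydroxy aldehyde can dehydrate or racemise, and the sense and level of induction rest on the shielding model. The fallback sets out from 1 and comes back at 6, and replaces catalyst control by auxiliary control:
- 1 is oxidised (NaClO2, NaH2PO4, 2-methyl-2-butene) to hexanoic acid F2.
- F2 is converted through its pivaloyl mixed anhydride (pivaloyl chloride, Et3N, LiCl, (R)-4-benzyloxazolidin-2-one) into (R)-4-benzyl-3-hexanoyloxazolidin-2-one F3.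
- The titanium enolate of F3 (TiCl4, i-Pr2NEt, CH2Cl2, 0 °C) is hydroxymethylated with s-trioxane to (R)-4-benzyl-3-[(S)-2-(hydroxymethyl)hexanoyl]oxazolidin-2-one F4.
- Silylation (TBSCl, imidazole) gives (R)-4-benzyl-3-[(S)-2-{[(tert-butyldimethylsilyl)oxy]methyl}hexanoyl]oxazolidin-2-one F5.
- LiBH4 (THF, MeOH) cleaves the auxiliary to (R)-2-{[(tert-butyldimethylsilyl)oxy]methyl}hexan-1-ol F6.
- Dess–Martin periodinane gives (S)-2-{[(tert-butyldimethylsilyl)oxy]methyl}hexanal F7, which is olefinated at once with 3 to give 6.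

Third, the chemoselective hydroboration (step 5). 9-BBN may also attack the diene, and the following oxidation may touch the allylic carbinol. The fallback sets out from 8 and comes back at 17, bypassing 12–16:
- Zinc-mediated asymmetric addition of methyl propiolate to 8 (Me2Zn, the ProPhenol ligand enantiomer that delivers the alkynyl group to the Si face of the aldehyde, toluene, 4 °C) gives methyl (4R,5E,7E,9R)-9-{[(tert-butyldimethylsilyl)oxy]methyl}-4-hydroxy-5-methyltrideca-5,7-dien-2-ynoate F8.
- Semihydrogenation (H2, Pd/CaCO3 poisoned by Pb(OAc)2, quinoline) and acid-catalysed closure of the Z-hydroxy ester give the butenolide (S)-5-[(2E,4E,6R)-6-{[(tert-butyldimethylsilyl)oxy]methyl}deca-2,4-dien-2-yl]furan-2(5H)-one F9.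
- Me2CuLi with Me3SiCl (THF, −78 °C) adds the methyl group anti to the C5 substituent (setting C4), and NBS added to the same flask brominates the resulting silyl ketene acetal to give 17.

## Further compounds

F1 | step 13 | (3R,4S,5E,7E)-8-iodo-3,7-dimethyl-4-[(triethylsilyl)oxy]octa-5,7-dien-2-one | I/C=C(\C)/C=C/[C@H](O[Si](CC)(CC)CC)[C@@H](C)C(C)=O
F2 | step 1 | hexanoic acid | CCCCCC(=O)O
F3 | step 1 | (R)-4-benzyl-3-hexanoyloxazolidin-2-one | CCCCCC(=O)N1[C@H](Cc2ccccc2)COC1=O
F4 | step 1 | (R)-4-benzyl-3-[(S)-2-(hydroxymethyl)hexanoyl]oxazolidin-2-one | CCCC[C@@H](CO)C(=O)N1[C@H](Cc2ccccc2)COC1=O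
F5 | step 1 | (R)-4-benzyl-3-[(S)-2-{[(tert-butyldimethylsilyl)oxy]methyl}hexanoyl]oxazolidin-2-one | CCCC[C@@H](CO[Si](C)(C)C(C)(C)C)C(=O)N1[C@H](Cc2ccccc2)COC1=O
F6 | step 1 | (R)-2-{[(tert-butyldimethylsilyl)oxy]methyl}hexan-1-ol | CCCC[C@@H](CO[Si](C)(C)C(C)(C)C)CO
F7 | step 1 | (S)-2-{[(tert-butyldimethylsilyl)oxy]methyl}hexanal | CCCC[C@@H](CO[Si](C)(C)C(C)(C)C)C=O
F8 | step 5 | methyl (4R,5E,7E,9R)-9-{[(tert-butyldimethylsilyl)oxy]methyl}-4-hydroxy-5-methyltrideca-5,7-dien-2-ynoate | CCCC[C@H](/C=C/C=C(\C)[C@@H](O)C#CC(=O)OC)CO[Si](C)(C)C(C)(C)C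
F9 | step 5 | (S)-5-[(2E,4E,6R)-6-{[(tert-butyldimethylsilyl)oxy]methyl}deca-2,4-dien-2-yl]furan-2(5H)-one | CCCC[C@H](/C=C/C=C(\C)[C@H]1OC(=O)C=C1)CO[Si](C)(C)C(C)(C)C
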